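Readings and results stem from a simulated flask for an exercise; the scatter is artificial.

At early times Z vanishes: in the birch flask, at 21 mM of Q, Z reads 0% after 0.500 h, L reads 87.6%, and X has climbed at 0.232 h⁻¹ of the charge.

| flask | Z | Q | remark | time |
|---|---|---|---|---|
| cedar | 0.046 M | 2.9 mM | run made earlier |  |
| birch | 0.046 M | 21 mM | run made earlier |  |
| grey | 0.046 M | 4.60 mM |  | 20 h |
| amber | 0.046 M | 12.0 mM |  | 20 h |
| ochre | 0.046 M | 29.0 mM |  | 20 h |

| run | time / h | Z / % | L / % | E / % | X / % |
|---|---|---|---|---|---|
| cedar | 1.33 | 0.3 | 70.1 | 2.8 | 26.0 |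
| cedar | 3.00 | 0 | 46.7 | 3.4 | 51.1 |
| cedar | 4.00 | 0 | 36.1 | 3.0 | 61.0 |
| cedar | 6.00 | 0 | 22.8 | 3.5 | 73.7 |
| cedar | 8.00 | 0 | 15.3 | 2.6 | 81.8 |
| cedar | 10.0 | 0.1 | 10.7 | 3.3 | 85.9 |
| birch | 0.500 | 0 | 87.6 | 0.6 | 11.6 |
| birch | 1.50 | 0 | 67.5 | 0.3 | 32.1 |
| birch | 3.00 | 0.4 | 46.1 | 0.7 | 53.6 |
| birch | 4.00 | 0 | 36.0 | 0 | 63.4 |
| birch | 6.00 | 0.2 | 22.2 | 0.2 | 76.8 |
| birch | 8.00 | 0 | 15.5 | 0.7 | 84.6 |
| birch | 10.0 | 0.3 | 11.4 | 1.2 | 88.4 |

(scatter of a reading: 0.3 percentage points)

- which of these there is most of at the end, counted by the Z in it, grey (E / L / Z / X)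
- which of these there is most of at the end, counted by the Z in it, amber (E / L / Z / X)
- which of these there is most of at the end, counted by the Z in it, ochre (E / L / Z / X)
- final amount of the leader among these, as a percentage of the Z charged, in grey
- final amount of the leader among these, as a percentage of the Z charged, in amber
- final amount of the leader among these, as a percentage of the Z charged, in ochre

- Q is the free proton; pH is minus the decimal logarithm of its molar concentration
- percentages count the Z that a species holds: one E counts as two
- the numbers in the tables scatter by 0.3 percentage points (one standard deviation)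

From near the top, L in the cedar flask falls below X by 3.00 h, with L at 46.7% and X at 51.1%. The L curves of cedar and birch lie together, at 36.1% and 36.0% after 4.00 h, although c(Q) differs by a factor of 7.24. The cedar readings of L at 4.00 h, 6.00 h and 8.00 h fall by shrinking steps. As a reading, these steps give a relaxation rate of 0.286 h⁻¹ and a level of 5.60%. After 20 h, the distance to that level has shrunk to 0.328% of itself.

E differs between these two runs. Within its scatter it stays level from the first reading, averaging 3.10% in cedar and 0.529% in birch. I read Z's loss as pseudo-first-order, with a constant proportional to c(Q). If so, the time Z lasts, and with it the E made, goes as one over c(Q). I therefore carry the side constant S, the share of E multiplied by c(Q): 0.0899 mM from cedar, and 0.111 mM from birch, where the same scatter of 0.3 percentage points sits on a smaller E, so I use the cedar value. Then X at the end is the charge less 5.60% and less S/c(Q), which gives me 92.4% for grey, 93.6% for amber and 94.1% for ochre.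

The forecast names X as leader in each flask, at 93%, 94% and 94.5%, noting that “E forms early and then stays flat”, and its figures stand slightly above mine, as in grey, where mine is lower.

The flasks end with X leading at 92.4% in grey, 93.6% in amber and 94.1% in ochre. Grey's X moves by 6 points once its time is cut to 9.67 h.

    Z + Q → G + Q + L (k = 0.768 M⁻¹ s⁻¹)
    G ⇌ D + Q, settled at all times (K = 1.00 × 10⁻⁹ M)
    Z → G + L (k = 6.52 × 10⁻⁶ s⁻¹)
    L ⇌ X (K = 18.1, k = 7.36 × 10⁻⁵ s⁻¹)
    Z + L → E (k = 0.00168 M⁻¹ s⁻¹)

S gives 1.95% of E for grey, where the flask holds 2.08%. On a neighbour of grey, charged with 0.0011 M of Q and read at the same time, S gives 8.17% of E and so 86.2% of X; the computed flask holds 7.56% of E and 87.2% of X.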